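## Retrosynthetic overview

- **Locants and last disconnections.** The side chain is numbered C1–C6 from ring A, the 2,4-disubstituted oxazole. Ring B is the 5-substituted oxazole. Target 14 ⇐ C3 ketone 13 (hydride delivered 1,3-syn and 1,2-anti) ⇐ 3-methylidene compound 12 (one carbon excised by ozone).
- **C3–C4 bond.** 12 ⇐ ligand-controlled Ni/Cr alkenylation. It joins vinylic bromide 7 (rings A and B, C1–C3) to (S)-2-acyloxypropanal 11 (C4–C6 plus the complete C16 ester). Neither half carries a protecting group.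
- **Fragments.** 7 ⇐ aldehyde 5 + 2,3-dibromopropene 6, a conjunctive linchpin that reacts first at its allylic carbon and then at its vinylic carbon. 5 ⇐ Suzuki–Miyaura union of 1 and 2. 11 ⇐ (S)-but-3-en-2-ol 8 + acid 9.
- **Enabling feature.** C3 lies between the C2 methylene and the C4 carbinol. Its hydroxyl is 1,3-syn to the C1 hydroxyl beside ring A and 1,2-anti to the C4 hydroxyl. C3 can therefore travel as an sp2 carbon (vinyl anion equivalent, then ketone) and be restored last by a reduction in which both chelates demand the same face.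
- **Rings.** None is formed in the route. Rings A and B are bought in 1 and 2 and are linked through the CH2 bridge in step 1.

Key step: step 6

Assumption: ligand L is N-[2-(4-isopropyl-4,5-dihydro-1,3-oxazol-2-yl)-6-methylphenyl]methanesulfonamide; (S)-L is taken to send the organochromium reagent to the Si face of an aldehyde and (R)-L to the Re face, and the two enantiomers are exchanged if a model aldehyde shows the opposite sense.

## Route

Step 1
Reactants: 1 methyl 2-(chloromethyl)-1,3-oxazole-4-carboxylate; 2 5-(4,4,5,5-tetramethyl-1,3,2-dioxaborolan-2-yl)-2-[tri(propan-2-yl)silyl]-1,3-oxazole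
Product: 4 methyl 2-[(1,3-oxazol-5-yl)methyl]-1,3-oxazole-4-carboxylate, via silylated bis-oxazole ester 3 (not isolated)
Conditions: Pd(dppf)Cl2 (5 mol %), K3PO4, THF/H2O, 65 °C; crude product, then 1 M HCl, THF, rt
Reagents that add atoms: none
Why: Suzuki–Miyaura coupling of a heterobenzylic chloride should work because zerovalent palladium inserts easily into the activated C–Cl bond of 1 and the C2 silyl group shields boronate 2 from protodeboronation, after which dilute acid cleaves the labile C2–Si bond of 3 by protodesilylation; no stereocentre is involved.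

Step 2
Reactants: 4 methyl 2-[(1,3-oxazol-5-yl)methyl]-1,3-oxazole-4-carboxylate
Product: 5 2-[(1,3-oxazol-5-yl)methyl]-1,3-oxazole-4-carbaldehyde
Conditions: i-Bu2AlH (1.2 equiv), CH2Cl2, −78 °C; aq. KNaC4H4O6 (tartrate)
Reagents that add atoms: none
Why: Partial ester reduction with i-Bu2AlH relies on the tetrahedral aluminium hemiacetal of the electron-poor oxazole-4-carboxylate, which is stable at −78 °C and collapses to the aldehyde only on work-up.

Step 3
Reactants: 5 2-[(1,3-oxazol-5-yl)methyl]-1,3-oxazole-4-carbaldehyde; 6 2,3-dibromoprop-1-ene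
Product: 7 (1R)-3-bromo-1-{2-[(1,3-oxazol-5-yl)methyl]-1,3-oxazol-4-yl}but-3-en-1-ol
Conditions: CrCl2 (3 equiv), (R)-L (3.3 equiv), Et3N (3.3 equiv), THF, rt; then 5 and 6, 0 °C; aqueous work-up (L recovered)
Reagents that add atoms: none
Why: Asymmetric Nozaki–Hiyama allylation (2-haloallylation): divalent chromium reduces only the allylic C–Br bond of 6 because no nickel is present, and the ligand-bound 2-bromoallylchromium reagent adds through a chair-like transition state to the Re face of 5, which sets C1 as R.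

Step 4
Reactants: 8 (2S)-but-3-en-2-ol; 9 14-methylpentadecanoic acid
Product: 10 (2S)-but-3-en-2-yl 14-methylpentadecanoate
Conditions: EDC·HCl, DMAP (cat.), CH2Cl2, 0 °C to rt
Reagents that add atoms: none
Why: Steglich esterification acylates the hydroxyl oxygen without touching the C–O bond of the stereocentre, so the S configuration of 8 becomes C5 of the target.

Step 5
Reactants: 10 (2S)-but-3-en-2-yl 14-methylpentadecanoate
Product: 11 (2S)-1-oxopropan-2-yl 14-methylpentadecanoate
Conditions: O3, CH2Cl2, −78 °C; Me2S, −78 °C to rt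
Reagents that add atoms: ozone [O-][O+]=O
Why: Ozonolysis with reductive work-up cleaves the only C=C bond under cold neutral conditions that should not epimerise the α-acyloxy aldehyde, which is used at once.

Step 6
Reactants: 7 (1R)-3-bromo-1-{2-[(1,3-oxazol-5-yl)methyl]-1,3-oxazol-4-yl}but-3-en-1-ol; 11 (2S)-1-oxopropan-2-yl 14-methylpentadecanoate
Product: 12 (2S,3S,6R)-3,6-dihydroxy-4-methylidene-6-{2-[(1,3-oxazol-5-yl)methyl]-1,3-oxazol-4-yl}hexan-2-yl 14-methylpentadecanoate (side chain 1R,4S,5S)
Conditions: CrCl2 (4 equiv), (S)-L (4.4 equiv), Et3N (4.4 equiv), NiCl2 (10 mol %), THF, rt; aqueous work-up (L recovered)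
Reagents that add atoms: none
Why: Nozaki–Hiyama–Kishi alkenylation: zerovalent nickel (made from NiCl2 by CrCl2) inserts into the vinylic C–Br bond of 7, the alkenyl group passes to trivalent chromium, and the ligand-bound alkenylchromium reagent adds to the aldehyde carbon of 11, which forms the C3–C4 bond. The closest known reaction type is the sulfonamide-ligand-controlled Ni/Cr coupling of 2-halo-1-alkenes with α-oxygenated aldehydes in late fragment unions. No ring is closed. The one new stereocentre, C4 (S), is set by the chiral ligand on chromium, which directs attack to the Si face of 11 and has to override the modest polar Felkin–Anh preference of the α-acyloxy aldehyde for the 4,5-anti isomer. The step needs chemoselectivity for the aldehyde over the ester, the free C1 hydroxyl, the acidic CH2 between rings A and B and the C2–H of ring B; this is secured because 11 holds the only aldehyde, 7 holds the only C(sp2)–Br bond, and organochromium reagents are barely basic. The covalent Cr–O bond of the product alkoxide should also hold back acyl migration from the C5 oxygen to the C4 oxygen.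

Step 7
Reactants: 12 (2S,3S,6R)-3,6-dihydroxy-4-methylidene-6-{2-[(1,3-oxazol-5-yl)methyl]-1,3-oxazol-4-yl}hexan-2-yl 14-methylpentadecanoate
Product: 13 (2S,3R,6R)-3,6-dihydroxy-4-oxo-6-{2-[(1,3-oxazol-5-yl)methyl]-1,3-oxazol-4-yl}hexan-2-yl 14-methylpentadecanoate (same spatial arrangement at C4; the descriptor changes by priority only)
Conditions: O3 (1 equiv, Sudan Red 7B end point), CH2Cl2, −78 °C; Me2S, −78 °C to rt
Reagents that add atoms: ozone [O-][O+]=O
Why: Ozonolysis should be selective because the 1,1-disubstituted alkene reacts much faster than the aromatic rings A and B, so one equivalent of ozone removes the extra carbon as formaldehyde and unveils the C3 ketone while the neutral work-up leaves C4 and the ester in place.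

Step 8
Reactants: 13 (2S,3R,6R)-3,6-dihydroxy-4-oxo-6-{2-[(1,3-oxazol-5-yl)methyl]-1,3-oxazol-4-yl}hexan-2-yl 14-methylpentadecanoate
Product: 14 (2S,3S,4S,6R)-3,4,6-trihydroxy-6-{2-[(1,3-oxazol-5-yl)methyl]-1,3-oxazol-4-yl}hexan-2-yl 14-methylpentadecanoate (side chain 1R,3S,4S,5S; target)
Conditions: Et2BOMe (2.2 equiv), THF/MeOH 4:1, −78 °C; NaBH4, −78 °C; pH 7 buffer, repeated evaporation from MeOH
Reagents that add atoms: none
Why: Narasaka–Prasad reduction: the diethylboron chelate between the C1 oxygen and the C3 carbonyl takes up external hydride axially to give the 1,3-syn diol, the five-membered chelate to the C4 oxygen demands the same face (1,2-anti), so C3 should be set as S, and NaBH4 at −78 °C leaves the ester untouched.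

## Compound list

1 | methyl 2-(chloromethyl)-1,3-oxazole-4-carboxylate | COC(=O)c1coc(CCl)n1 | starting material
2 | 5-(4,4,5,5-tetramethyl-1,3,2-dioxaborolan-2-yl)-2-[tri(propan-2-yl)silyl]-1,3-oxazole | CC(C)[Si](C(C)C)(C(C)C)c1ncc(o1)B1OC(C)(C)C(C)(C)O1 | starting material
3 | methyl 2-({2-[tri(propan-2-yl)silyl]-1,3-oxazol-5-yl}methyl)-1,3-oxazole-4-carboxylate | COC(=O)c1coc(Cc2cnc(o2)[Si](C(C)C)(C(C)C)C(C)C)n1 | intermediate
4 | methyl 2-[(1,3-oxazol-5-yl)methyl]-1,3-oxazole-4-carboxylate | COC(=O)c1coc(Cc2cnco2)n1 | intermediate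
5 | 2-[(1,3-oxazol-5-yl)methyl]-1,3-oxazole-4-carbaldehyde | O=Cc1coc(Cc2cnco2)n1 | intermediate
6 | 2,3-dibromoprop-1-ene | C=C(Br)CBr | starting material
7 | (1R)-3-bromo-1-{2-[(1,3-oxazol-5-yl)methyl]-1,3-oxazol-4-yl}but-3-en-1-ol | C=C(Br)C[C@@H](O)c1coc(Cc2cnco2)n1 | intermediate
8 | (2S)-but-3-en-2-ol | C[C@H](O)C=C | starting material
9 | 14-methylpentadecanoic acid | CC(C)CCCCCCCCCCCCC(=O)O | starting material
10 | (2S)-but-3-en-2-yl 14-methylpentadecanoate | CC(C)CCCCCCCCCCCCC(=O)O[C@@H](C)C=C | intermediate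
11 | (2S)-1-oxopropan-2-yl 14-methylpentadecanoate | CC(C)CCCCCCCCCCCCC(=O)O[C@@H](C)C=O | intermediate
12 | (2S,3S,6R)-3,6-dihydroxy-4-methylidene-6-{2-[(1,3-oxazol-5-yl)methyl]-1,3-oxazol-4-yl}hexan-2-yl 14-methylpentadecanoate | CC(C)CCCCCCCCCCCCC(=O)O[C@@H](C)[C@@H](O)C(=C)C[C@@H](O)c1coc(Cc2cnco2)n1 | intermediate
13 | (2S,3R,6R)-3,6-dihydroxy-4-oxo-6-{2-[(1,3-oxazol-5-yl)methyl]-1,3-oxazol-4-yl}hexan-2-yl 14-methylpentadecanoate | CC(C)CCCCCCCCCCCCC(=O)O[C@@H](C)[C@@H](O)C(=O)C[C@@H](O)c1coc(Cc2cnco2)n1 | intermediate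
14 | (2S,3S,4S,6R)-3,4,6-trihydroxy-6-{2-[(1,3-oxazol-5-yl)methyl]-1,3-oxazol-4-yl}hexan-2-yl 14-methylpentadecanoate | CC(C)CCCCCCCCCCCCC(=O)O[C@@H](C)[C@@H](O)[C@@H](O)C[C@@H](O)c1coc(Cc2cnco2)n1 | target

## Step count and risks

Total step count: 8. Longest linear sequence: 6 steps (1, 2, 3, 6, 7, 8).

**Step 6.**
- What may go wrong: ligand control may lose against the Felkin–Anh bias of the aldehyde (poor facial selectivity). The vinylic bromide may be activated slowly. The acyl group may migrate in the product alkoxide.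
- Fallback: C4 is set by hydride addition instead of by the C–C bond formation. Starting from 7, the C1 hydroxyl is silylated (TBSCl, imidazole, DMF) to the tert-butyldimethylsilyl ether F1. Ligand-free coupling of this ether with 11 (CrCl2, NiCl2 cat., DMSO) gives the allylic alcohol epimer mixture F2. Dess–Martin oxidation turns both epimers into the α'-acyloxy enone F3. Luche reduction (NaBH4, CeCl3·7H2O, MeOH, −78 °C) should add hydride anti to the C5–O bond (polar Felkin–Anh, 4,5-syn) and give the single allylic alcohol F4. HF·pyridine in THF removes the silyl group, and the route is rejoined at 12.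

**Step 3.**
- What may go wrong: enantioselectivity may erode because the ring nitrogen atoms bind to chromium. The 2-bromoallyl metal may lose bromide and escape as allene.
- Fallback: the vinylic bromide is built from an alkyne. Starting from 5, propargylation with allenylboronic acid pinacol ester is run in toluene at −20 °C. The catalyst is (R)-3,3'-bis(2,4,6-triisopropylphenyl)-1,1'-binaphthyl-2,2'-diyl hydrogen phosphate. This should give the homopropargylic alcohol F5. Bromoboration of the terminal alkyne with B-bromo-9-borabicyclo[3.3.1]nonane (CH2Cl2, 0 °C), followed by protonolysis with AcOH, places bromine on the internal carbon and returns to the route at 7.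

**Step 7.**
- What may go wrong: ozone may over-oxidise ring B, and the α-hydroxy ketone may degrade during work-up.
- Fallback: a two-stage osmium-based cleavage on a protected substrate. Starting from 12, both hydroxyls are silylated (TESCl, imidazole, CH2Cl2) to the bis(triethylsilyl) ether F6. OsO4 (cat.) with NMO gives the vicinal diol F7. NaIO4 can cleave only its C3–CH2OH bond, because the C4 oxygen is blocked, and gives the protected ketone F8. AcOH/THF/H2O removes both silyl groups and the route is rejoined at 13.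

## Further compounds

F1 | step 6 | 4-[(1R)-3-bromo-1-{[tert-butyl(dimethyl)silyl]oxy}but-3-en-1-yl]-2-[(1,3-oxazol-5-yl)methyl]-1,3-oxazole | C=C(Br)C[C@@H](O[Si](C)(C)C(C)(C)C)c1coc(Cc2cnco2)n1
F2 | step 6 | (2S,6R)-6-{[tert-butyl(dimethyl)silyl]oxy}-3-hydroxy-4-methylidene-6-{2-[(1,3-oxazol-5-yl)methyl]-1,3-oxazol-4-yl}hexan-2-yl 14-methylpentadecanoate (both epimers at the new carbinol) | CC(C)CCCCCCCCCCCCC(=O)O[C@@H](C)C(O)C(=C)C[C@@H](O[Si](C)(C)C(C)(C)C)c1coc(Cc2cnco2)n1
F3 | step 6 | (2S,6R)-6-{[tert-butyl(dimethyl)silyl]oxy}-4-methylidene-3-oxo-6-{2-[(1,3-oxazol-5-yl)methyl]-1,3-oxazol-4-yl}hexan-2-yl 14-methylpentadecanoate | CC(C)CCCCCCCCCCCCC(=O)O[C@@H](C)C(=O)C(=C)C[C@@H](O[Si](C)(C)C(C)(C)C)c1coc(Cc2cnco2)n1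
F4 | step 6 | (2S,3S,6R)-6-{[tert-butyl(dimethyl)silyl]oxy}-3-hydroxy-4-methylidene-6-{2-[(1,3-oxazol-5-yl)methyl]-1,3-oxazol-4-yl}hexan-2-yl 14-methylpentadecanoate | CC(C)CCCCCCCCCCCCC(=O)O[C@@H](C)[C@@H](O)C(=C)C[C@@H](O[Si](C)(C)C(C)(C)C)c1coc(Cc2cnco2)n1
F5 | step 3 | (1R)-1-{2-[(1,3-oxazol-5-yl)methyl]-1,3-oxazol-4-yl}but-3-yn-1-ol | C#CC[C@@H](O)c1coc(Cc2cnco2)n1
F6 | step 7 | (2S,3S,6R)-4-methylidene-6-{2-[(1,3-oxazol-5-yl)methyl]-1,3-oxazol-4-yl}-3,6-bis[(triethylsilyl)oxy]hexan-2-yl 14-methylpentadecanoate | CC(C)CCCCCCCCCCCCC(=O)O[C@@H](C)[C@@H](O[Si](CC)(CC)CC)C(=C)C[C@@H](O[Si](CC)(CC)CC)c1coc(Cc2cnco2)n1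
F7 | step 7 | (2S,3R,6R)-4-hydroxy-4-(hydroxymethyl)-6-{2-[(1,3-oxazol-5-yl)methyl]-1,3-oxazol-4-yl}-3,6-bis[(triethylsilyl)oxy]hexan-2-yl 14-methylpentadecanoate (configuration at the tertiary carbinol irrelevant) | CC(C)CCCCCCCCCCCCC(=O)O[C@@H](C)[C@@H](O[Si](CC)(CC)CC)C(O)(CO)C[C@@H](O[Si](CC)(CC)CC)c1coc(Cc2cnco2)n1
F8 | step 7 | (2S,3R,6R)-6-{2-[(1,3-oxazol-5-yl)methyl]-1,3-oxazol-4-yl}-4-oxo-3,6-bis[(triethylsilyl)oxy]hexan-2-yl 14-methylpentadecanoate | CC(C)CCCCCCCCCCCCC(=O)O[C@@H](C)[C@@H](O[Si](CC)(CC)CC)C(=O)C[C@@H](O[Si](CC)(CC)CC)c1coc(Cc2cnco2)n1
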